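**Retrosynthetic overview**
1. Last bond, C3(pyranone)–CH2(aryl): Knoevenagel condensation and Hantzsch-ester reduction between a free catechol aldehyde and the finished hydroxypropyl pyranone, with no protecting groups left.
2. Key bond, C6(pyranone)–CH2(side chain): the C–Cl carbon of 6-chloro-4-hydroxy-2-pyranone (acid-chloride oxidation level) and the CH2 of (S)-propylene oxide, both electrophiles, are joined by nickel-catalysed reductive coupling through a pyranon-6-yl nickel species (a masked acyl anion). The stereocentre arrives ready-made in the epoxide.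
3. Aryl–acetyl bond: 2-bromo-3,4,5-trimethoxybenzaldehyde plus an α-ethoxyvinyl stannane (acetyl anion equivalent); the new acetyl group then steers removal of the two neighbouring O-methyl groups.
4. Rings: the benzene ring is bought. The 2-pyranone ring is the only ring made, and it is made first, by self-condensation of malonyl dichloride.

Assumption: 2-bromo-3,4,5-trimethoxybenzaldehyde is bought as a catalogue compound (otherwise it is one NBS bromination from 3,4,5-trimethoxybenzaldehyde).

**Step 1**
Reactants: 1 malonyl dichloride (2 equiv)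
Product: 4 6-chloro-4-hydroxy-2H-pyran-2-one, via pyranone-3-carbonyl chloride 2 (not isolated), via pyranone-3-carboxylic acid 3 (not isolated)
Conditions: neat, N2, 25 °C, 3 d; then H2O (1.1 equiv), 1,4-dioxane, 90 °C, 1 h
Reagents that add atoms: none
Why: Known self-condensation of malonyl dichloride (C-acylation of one molecule by a second, then O-acylative ring closure in which the enolised COCl carbon becomes C6–Cl), followed by hydrolysis of the 3-COCl group and decarboxylation of the resulting vinylogous β-keto acid; no stereocentre.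

**Step 2 (key step)**
Reactants: 4 6-chloro-4-hydroxy-2H-pyran-2-one; 5 (S)-propylene oxide (2 equiv)
Product: 7 4-hydroxy-6-[(2S)-2-hydroxypropyl]-2H-pyran-2-one, via (2S)-1-iodopropan-2-ol 6 (not isolated)
Conditions: NiBr2·glyme (10 mol %), 2,2'-bipyridine (10 mol %), NaI (50 mol %), Mn powder (2 equiv), DMPU, 40 °C, 16 h; then 1 M HCl
Reagents that add atoms: none
Why: Proposed new method: nickel-catalysed reductive cross-electrophile coupling. Iodide, with the acidic 4-OH of 4 as the only proton source, opens the epoxide at its CH2 terminus to iodohydrin 6. Ni(0)/bipyridine inserts into the vinylogous acid-chloride bond C6–Cl to give a pyranon-6-yl nickel species, which acts as an α-oxyvinyl (acyl-anion-type) nucleophile. This captures the primary radical formed from 6 and reductively eliminates, with Mn turning the nickel over, so two natively electrophilic carbons are joined. The carbinol carbon is never a reacting centre and keeps the (S) configuration of 5. The closest known reaction type is the Ni/bipyridine/iodide reductive coupling of aryl and vinyl halides with terminal epoxides, which opens enantiopure epoxides at the less hindered carbon without loss of ee, together with the Ni-catalysed reductive coupling of acid chlorides with alkyl iodides.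

**Step 3**
Reactants: 8 2-bromo-3,4,5-trimethoxybenzaldehyde; 9 tributyl(1-ethoxyethenyl)stannane
Product: 11 2-acetyl-3,4,5-trimethoxybenzaldehyde, via aryl enol ether 10 (not isolated)
Conditions: PdCl2(PPh3)2 (5 mol %), toluene, 100 °C, 16 h; then 2 M HCl, THF, 25 °C, 1 h
Reagents that add atoms: water, O
Why: Migita–Kosugi–Stille coupling in which the α-ethoxyvinyl stannane serves as an acetyl anion equivalent at the C–Br carbon (oxidative addition is helped by the ortho formyl group, the free aldehyde is tolerated, and the acetyl group lands where Friedel–Crafts acylation of a benzaldehyde cannot reach), after which dilute acid hydrolyses the enol ether to the methyl ketone; no stereocentre.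

**Step 4**
Reactants: 11 2-acetyl-3,4,5-trimethoxybenzaldehyde
Product: 13 2-acetyl-3,4-dihydroxy-5-methoxybenzaldehyde, via cyclic chloroborate 12 (not isolated)
Conditions: BCl3 (3 equiv), CH2Cl2, −78 → 25 °C, 12 h; then ice/1 M HCl
Reagents that add atoms: none
Why: Chelation-controlled Lewis-acid ether cleavage: BCl3 bound to the acetyl oxygen cleaves the ortho 3-OMe, the resulting aryl–OBCl2 cleaves only the adjacent 4-OMe while closing the five-membered catechol borate, and the 5-OMe, which has no carbonyl neighbour and faces a boron already tied up in the ring, survives (the known 2,3,4-trimethoxyaryl carbonyl to 2,3-dihydroxy-4-methoxy pattern); no stereocentre.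

**Step 5**
Reactants: 13 2-acetyl-3,4-dihydroxy-5-methoxybenzaldehyde; 7 4-hydroxy-6-[(2S)-2-hydroxypropyl]-2H-pyran-2-one
Product: 15 penicanesin D, via Knoevenagel alkylidene 14 (not isolated)
Conditions: Hantzsch ester (1.2 equiv), EtOH (degassed), N2, 50 °C, 12 h
Reagents that add atoms: none
Why: Three-component reductive alkylation (Knoevenagel condensation at C3 of the acidic 4-hydroxypyranone, then conjugate transfer hydrogenation of the alkylidene-1,3-dicarbonyl by the Hantzsch ester), which needs no amine catalyst that could trigger aldol closure of the o-acetylbenzaldehyde, leaves the aryl ketone untouched and does not involve the (S)-carbinol.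

**Compound list**
1 | malonyl dichloride | O=C(Cl)CC(=O)Cl | starting material
2 | 6-chloro-4-hydroxy-2-oxo-2H-pyran-3-carbonyl chloride | O=C(Cl)c1c(O)cc(Cl)oc1=O | intermediate
3 | 6-chloro-4-hydroxy-2-oxo-2H-pyran-3-carboxylic acid | O=C(O)c1c(O)cc(Cl)oc1=O | intermediate
4 | 6-chloro-4-hydroxy-2H-pyran-2-one | O=c1cc(O)cc(Cl)o1 | intermediate
5 | (S)-propylene oxide, (2S)-2-methyloxirane | C[C@H]1CO1 | starting material
6 | (2S)-1-iodopropan-2-ol | C[C@H](O)CI | intermediate
7 | 4-hydroxy-6-[(2S)-2-hydroxypropyl]-2H-pyran-2-one | O=c1cc(O)cc(C[C@H](C)O)o1 | intermediate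
8 | 2-bromo-3,4,5-trimethoxybenzaldehyde | O=Cc1cc(OC)c(OC)c(OC)c1Br | starting material
9 | tributyl(1-ethoxyethenyl)stannane | CCCC[Sn](CCCC)(CCCC)C(=C)OCC | starting material
10 | 2-(1-ethoxyethenyl)-3,4,5-trimethoxybenzaldehyde | O=Cc1cc(OC)c(OC)c(OC)c1C(=C)OCC | intermediate
11 | 2-acetyl-3,4,5-trimethoxybenzaldehyde | O=Cc1cc(OC)c(OC)c(OC)c1C(C)=O | intermediate
12 | 4-acetyl-2-chloro-7-methoxy-1,3,2-benzodioxaborole-5-carbaldehyde | O=Cc1cc(OC)c2OB(Cl)Oc2c1C(C)=O | intermediate
13 | 2-acetyl-3,4-dihydroxy-5-methoxybenzaldehyde | O=Cc1cc(OC)c(O)c(O)c1C(C)=O | intermediate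
14 | 3-[(2-acetyl-3,4-dihydroxy-5-methoxyphenyl)methylidene]-6-[(2S)-2-hydroxypropyl]-2H-pyran-2,4(3H)-dione | COc1cc(C=C2C(=O)OC(C[C@H](C)O)=CC2=O)c(C(C)=O)c(O)c1O | intermediate
15 | penicanesin D, 3-[(2-acetyl-3,4-dihydroxy-5-methoxyphenyl)methyl]-4-hydroxy-6-[(2S)-2-hydroxypropyl]-2H-pyran-2-one | COc1cc(Cc2c(O)cc(C[C@H](C)O)oc2=O)c(C(C)=O)c(O)c1O | target

**Step count**
Total steps: 5. Longest linear sequence: 3 steps (steps 1, 2, 5 or steps 3, 4, 5).

**Steps most likely to fail, with fallbacks**

Step 2. The coupling has not been run on a chloropyranone carrying a free, acidic OH; the chloride may simply be reduced or homocoupled, and a little epoxide may open at the wrong carbon. The fallback sets out from 4 and returns at 7; it makes the C6–CH2 bond with normal polarity and sets the stereocentre by reduction. Pd-catalysed acetonylation of 4 with the tin enolate formed in situ from isopropenyl acetate and Bu3SnOMe (PdCl2[P(o-tol)3]2, toluene, 100 °C) gives 4-hydroxy-6-(2-oxopropyl)-2H-pyran-2-one F1. A Prelog-selective alcohol dehydrogenase (ADH-A of Rhodococcus ruber, NADH, i-PrOH, pH 7 buffer, 30 °C) then reduces the methyl ketone from its Re face to the (S)-carbinol 7.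

Step 4. The double demethylation runs next to a free aldehyde and may stop at the monophenol or go on to the third ether. The fallback sets out from 8 and returns at 12; it removes the two methyl groups under two separate controls. AlCl3 in CH2Cl2 at 25 °C cleaves only the central 4-OMe of 8 (para to the formyl group, as in the trimethoxybenzaldehyde-to-syringaldehyde cleavage) and gives 2-bromo-4-hydroxy-3,5-dimethoxybenzaldehyde F2. Coupling with 9 as in step 3 gives 2-(1-ethoxyethenyl)-4-hydroxy-3,5-dimethoxybenzaldehyde F3, which the acidic work-up hydrolyses to 2-acetyl-4-hydroxy-3,5-dimethoxybenzaldehyde F4. BCl3 (2 equiv, −78 to 0 °C) then has only the 3-OMe to cleave, which is activated from both sides (acetyl chelate and the 4-O–BCl2 group), and closes the cyclic chloroborate 12; the work-up of step 4 turns this into 13.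

Step 5. The o-acetyl catechol aldehyde 13 can close to an indanone by aldol reaction, form bis-pyranone adducts or oxidise in air. The fallback sets out from 8 and 7 and returns at 15; it reverses the order so that the union is run on the robust bromo aldehyde. The same Hantzsch-ester reductive alkylation of 7 with 8 passes through 3-[(2-bromo-3,4,5-trimethoxyphenyl)methylidene]-6-[(2S)-2-hydroxypropyl]-2H-pyran-2,4(3H)-dione F5 and gives 3-[(2-bromo-3,4,5-trimethoxyphenyl)methyl]-4-hydroxy-6-[(2S)-2-hydroxypropyl]-2H-pyran-2-one F6. Coupling with 9 (Pd(PPh3)4, Et3N, dioxane, 100 °C) gives 3-{[2-(1-ethoxyethenyl)-3,4,5-trimethoxyphenyl]methyl}-4-hydroxy-6-[(2S)-2-hydroxypropyl]-2H-pyran-2-one F7, hydrolysed by dilute acid to 3-[(2-acetyl-3,4,5-trimethoxyphenyl)methyl]-4-hydroxy-6-[(2S)-2-hydroxypropyl]-2H-pyran-2-one F8. BCl3 as in step 4 gives the cyclic aryl chloroborate F9, and aqueous work-up gives 15.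

**Further compounds**
F1 | step 2 | 4-hydroxy-6-(2-oxopropyl)-2H-pyran-2-one | CC(=O)Cc1cc(O)cc(=O)o1
F2 | step 4 | 2-bromo-4-hydroxy-3,5-dimethoxybenzaldehyde | O=Cc1cc(OC)c(O)c(OC)c1Br
F3 | step 4 | 2-(1-ethoxyethenyl)-4-hydroxy-3,5-dimethoxybenzaldehyde | O=Cc1cc(OC)c(O)c(OC)c1C(=C)OCC
F4 | step 4 | 2-acetyl-4-hydroxy-3,5-dimethoxybenzaldehyde | O=Cc1cc(OC)c(O)c(OC)c1C(C)=O
F5 | step 5 | 3-[(2-bromo-3,4,5-trimethoxyphenyl)methylidene]-6-[(2S)-2-hydroxypropyl]-2H-pyran-2,4(3H)-dione | COc1cc(C=C2C(=O)OC(C[C@H](C)O)=CC2=O)c(Br)c(OC)c1OC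
F6 | step 5 | 3-[(2-bromo-3,4,5-trimethoxyphenyl)methyl]-4-hydroxy-6-[(2S)-2-hydroxypropyl]-2H-pyran-2-one | COc1cc(Cc2c(O)cc(C[C@H](C)O)oc2=O)c(Br)c(OC)c1OC
F7 | step 5 | 3-{[2-(1-ethoxyethenyl)-3,4,5-trimethoxyphenyl]methyl}-4-hydroxy-6-[(2S)-2-hydroxypropyl]-2H-pyran-2-one | COc1cc(Cc2c(O)cc(C[C@H](C)O)oc2=O)c(C(=C)OCC)c(OC)c1OC
F8 | step 5 | 3-[(2-acetyl-3,4,5-trimethoxyphenyl)methyl]-4-hydroxy-6-[(2S)-2-hydroxypropyl]-2H-pyran-2-one | COc1cc(Cc2c(O)cc(C[C@H](C)O)oc2=O)c(C(C)=O)c(OC)c1OC
F9 | step 5 | cyclic aryl chloroborate of 15 (other OH groups drawn free) | COc1cc(Cc3c(O)cc(C[C@H](C)O)oc3=O)c(C(C)=O)c2OB(Cl)Oc12
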